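## Retrosynthetic overview

1. Ring C is closed last: the O1–C2 bond forms by oxidative (p‑quinone‑methide) cyclisation of a 2'‑hydroxy‑α‑hydroxy‑dihydrochalcone, with C2 set trans to C3.
2. The C4–C4a bond comes from ortho‑lithiation of the ring‑A MOM ether and addition to an α‑silyloxy ester. C3 and the benzylic CH2 come from methyl (R)‑glycidate (the L‑serine‑derived enantiomer) and a 2,4‑bis(MOM‑oxy)phenyl cuprate.
3. Ring A is built by a Danheiser benzannulation (4π ring opening, [2+2], 4π ring opening, 6π electrocyclisation) of a siloxyalkyne with 3‑methoxycyclobutenone. This places the side chain between two oxygens with OMe para to it.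
4. The siloxyalkyne comes from (+)‑limonene oxide by periodate cleavage, esterification, MeMgBr addition and Kowalski homologation. Limonene C4 becomes the side‑chain stereocentre.
5. Ring order: A (benzannulation), B (bought), C (cyclisation).

Assumption: 3‑methoxycyclobut‑2‑en‑1‑one is treated as a catalogue compound (its 3‑ethoxy homologue is). Commercial (+)‑limonene oxide is a cis/trans mixture, which does not matter because both epoxide carbons become carbonyls.

## Route

**Step 1**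
Reactants: 1, (+)‑limonene 1,2‑oxide (4R, cis/trans mixture)
Product: 2, (3R)‑6‑oxo‑3‑(prop‑1‑en‑2‑yl)heptanal
Conditions: H5IO6, THF/H2O, 0 °C to rt
Reagents that add atoms: water, O (second carbonyl oxygen)
Why: Epoxide hydrolysis and Malaprade glycol cleavage open the ring; the isopropenyl group is untouched and the C4 stereocentre is not involved.

**Step 2**
Reactants: 2
Product: 3, methyl (3R)‑6‑oxo‑3‑(prop‑1‑en‑2‑yl)heptanoate
Conditions: PDC, MeOH, DMF, rt
Reagents that add atoms: methanol, CO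
Why: Oxidative esterification through the methyl hemiacetal converts only the aldehyde; ketone and alkene are inert.

**Step 3**
Reactants: 3
Product: 4, methyl (3R)‑6‑methyl‑3‑(prop‑1‑en‑2‑yl)‑6‑(triethylsilyloxy)heptanoate
Conditions: MeMgBr (1.1 equiv), THF, −78 °C; then TESOTf, 2,6‑lutidine, −78 to 0 °C
Reagents that add atoms: methylmagnesium bromide, C[Mg]Br; TESOTf, CC[Si](CC)(CC)OS(=O)(=O)C(F)(F)F
Why: Grignard 1,2‑addition is much faster at the ketone than at the ester at −78 °C, and the alkoxide is silylated in situ.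

**Step 4**
Reactants: 4
Product: 5, triisopropyl{[(4R)‑7‑methyl‑4‑(prop‑1‑en‑2‑yl)‑7‑(triethylsilyloxy)oct‑1‑yn‑1‑yl]oxy}silane
Conditions: CH2Br2, LiTMP, THF, −78 °C; LiHMDS; n‑BuLi, −78 to 25 °C; then i‑Pr3SiCl, −78 to 0 °C
Reagents that add atoms: dibromomethane, BrCBr (one carbon); TIPSCl, CC(C)[Si](Cl)(C(C)C)C(C)C
Why: Kowalski ester homologation (carbenoid 1,2‑shift) gives the lithium ynolate, which is O‑silylated; the stereocentre is β to the reacting carbon and untouched.

**Step 5 (key step)**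
Reactants: 5; 6, 3‑methoxycyclobut‑2‑en‑1‑one
Product: 7, 5‑methoxy‑2‑[(2R)‑5‑methyl‑2‑(prop‑1‑en‑2‑yl)‑5‑(triethylsilyloxy)hexyl]‑3‑(triisopropylsilyloxy)phenol
Conditions: toluene, 80 °C then 110 °C
Reagents that add atoms: none
Why: Danheiser benzannulation: 6 opens (4π) to a methoxyvinylketene, which adds [2+2] to the siloxyalkyne; 4π opening and 6π electrocyclisation then give the phenol, with ketene/ynol‑ether polarity placing the alkyl group between OH and OTIPS and OMe para.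

**Step 6**
Reactants: 7
Product: 8, 5‑methoxy‑1‑(methoxymethoxy)‑2‑[(2R)‑5‑methyl‑2‑(prop‑1‑en‑2‑yl)‑5‑(triethylsilyloxy)hexyl]‑3‑(triisopropylsilyloxy)benzene
Conditions: MOMCl, i‑Pr2NEt, CH2Cl2, 0 °C to rt
Reagents that add atoms: MOMCl, COCCl
Why: Phenol O‑alkylation; the MOM group protects the future O1 and serves as the ortho‑directing group.

**Step 7**
Reactants: 9, 4‑bromoresorcinol
Product: 10, 1‑bromo‑2,4‑bis(methoxymethoxy)benzene
Conditions: MOMCl, i‑Pr2NEt, CH2Cl2, 0 °C to rt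
Reagents that add atoms: MOMCl, COCCl
Why: Standard double phenol protection so the aryl bromide can be metallated.

**Step 8**
Reactants: 10; 11, methyl (R)‑glycidate
Product: 12, methyl (2R)‑3‑[2,4‑bis(methoxymethoxy)phenyl]‑2‑hydroxypropanoate
Conditions: Mg, THF; then CuI (10 mol %), 11, −40 to −20 °C
Reagents that add atoms: none
Why: Copper‑catalysed SN2 epoxide opening at the unsubstituted C3; the C2 stereocentre is not touched, so the (R)‑α‑hydroxy ester results.

**Step 9**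
Reactants: 12
Product: 13, methyl (2R)‑3‑[2,4‑bis(methoxymethoxy)phenyl]‑2‑(triethylsilyloxy)propanoate
Conditions: TESCl, imidazole, DMF, 0 °C
Reagents that add atoms: TESCl, CC[Si](Cl)(CC)CC
Why: Silylation masks the α‑hydroxyl for the organolithium step.

**Step 10**
Reactants: 8; 13
Product: 14, (2R)‑3‑[2,4‑bis(methoxymethoxy)phenyl]‑1‑{6‑methoxy‑2‑(methoxymethoxy)‑3‑[(2R)‑5‑methyl‑2‑(prop‑1‑en‑2‑yl)‑5‑(triethylsilyloxy)hexyl]‑4‑(triisopropylsilyloxy)phenyl}‑2‑(triethylsilyloxy)propan‑1‑one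
Conditions: 8, n‑BuLi, TMEDA, THF, 0 °C; then 13, −78 °C, quench cold
Reagents that add atoms: none
Why: Directed ortho‑metalation occurs between OMOM and OMe, and acyl substitution on the ester stops at the hindered 2,6‑dioxygenated aryl ketone; no bond to C3 is broken.

**Step 11**
Reactants: 14
Product: 15, (2R)‑3‑(2,4‑dihydroxyphenyl)‑2‑hydroxy‑1‑{2‑hydroxy‑3‑[(2R)‑5‑hydroxy‑5‑methyl‑2‑(prop‑1‑en‑2‑yl)hexyl]‑6‑methoxy‑4‑(triisopropylsilyloxy)phenyl}propan‑1‑one
Conditions: HCl (about 2 M), MeOH/THF, rt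
Reagents that add atoms: none
Why: Acid solvolysis removes the three aryl MOM acetals and both TES ethers, while the aryl TIPS ether survives and keeps O7 masked.

**Step 12**
Reactants: 15
Product: 16, (2R,3R)‑2‑(2,4‑dihydroxyphenyl)‑3‑hydroxy‑8‑[(2R)‑5‑hydroxy‑5‑methyl‑2‑(prop‑1‑en‑2‑yl)hexyl]‑5‑methoxy‑7‑(triisopropylsilyloxy)‑2,3‑dihydro‑4H‑chromen‑4‑one
Conditions: DDQ (1.0 equiv), THF, 0 °C to rt; then CSA (cat.)
Reagents that add atoms: none
Why: DDQ dehydrogenates the 4‑hydroxybenzyl unit to a p‑quinone methide, and intramolecular oxa‑Michael addition of the chelated 2'‑OH closes ring C; ring closure is reversible, so C2 settles trans (diequatorial) to the serine‑derived C3, giving 2R.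

**Step 13**
Reactants: 16
Product: 17, (2R,3R)‑2‑(2,4‑dihydroxyphenyl)‑3,7‑dihydroxy‑8‑[(2R)‑5‑hydroxy‑5‑methyl‑2‑(prop‑1‑en‑2‑yl)hexyl]‑5‑methoxy‑2,3‑dihydro‑4H‑chromen‑4‑one (target)
Conditions: TBAF, AcOH (1:1), THF, 0 °C
Reagents that add atoms: none
Why: Fluoride cleaves the aryl silyl ether; buffering avoids base‑induced ring opening or epimerisation of the flavanonol.

## Compound list

1 | (+)‑limonene 1,2‑oxide (4R, cis/trans) | CC12CC[C@@H](C(C)=C)CC1O2 | starting material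
2 | (3R)‑6‑oxo‑3‑(prop‑1‑en‑2‑yl)heptanal | O=CC[C@@H](CCC(C)=O)C(C)=C | intermediate
3 | methyl (3R)‑6‑oxo‑3‑(prop‑1‑en‑2‑yl)heptanoate | COC(=O)C[C@@H](CCC(C)=O)C(C)=C | intermediate
4 | methyl (3R)‑6‑methyl‑3‑(prop‑1‑en‑2‑yl)‑6‑(triethylsilyloxy)heptanoate | COC(=O)C[C@@H](CCC(C)(C)O[Si](CC)(CC)CC)C(C)=C | intermediate
5 | triisopropyl{[(4R)‑7‑methyl‑4‑(prop‑1‑en‑2‑yl)‑7‑(triethylsilyloxy)oct‑1‑yn‑1‑yl]oxy}silane | CC(C)[Si](OC#CC[C@@H](CCC(C)(C)O[Si](CC)(CC)CC)C(C)=C)(C(C)C)C(C)C | intermediate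
6 | 3‑methoxycyclobut‑2‑en‑1‑one | COC1=CC(=O)C1 | starting material
7 | 5‑methoxy‑2‑[(2R)‑5‑methyl‑2‑(prop‑1‑en‑2‑yl)‑5‑(triethylsilyloxy)hexyl]‑3‑(triisopropylsilyloxy)phenol | COc1cc(O)c(C[C@@H](CCC(C)(C)O[Si](CC)(CC)CC)C(C)=C)c(O[Si](C(C)C)(C(C)C)C(C)C)c1 | intermediate
8 | MOM ether of 7 | COCOc1cc(OC)cc(O[Si](C(C)C)(C(C)C)C(C)C)c1C[C@@H](CCC(C)(C)O[Si](CC)(CC)CC)C(C)=C | intermediate
9 | 4‑bromoresorcinol | Oc1ccc(Br)c(O)c1 | starting material
10 | 1‑bromo‑2,4‑bis(methoxymethoxy)benzene | COCOc1ccc(Br)c(OCOC)c1 | intermediate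
11 | methyl (R)‑glycidate | COC(=O)[C@H]1CO1 | starting material
12 | methyl (2R)‑3‑[2,4‑bis(methoxymethoxy)phenyl]‑2‑hydroxypropanoate | COC(=O)[C@H](O)Cc1ccc(OCOC)cc1OCOC | intermediate
13 | methyl (2R)‑3‑[2,4‑bis(methoxymethoxy)phenyl]‑2‑(triethylsilyloxy)propanoate | COC(=O)[C@H](O[Si](CC)(CC)CC)Cc1ccc(OCOC)cc1OCOC | intermediate
14 | protected α‑silyloxy dihydrochalcone (name in step 10) | COCOc1c(C[C@@H](CCC(C)(C)O[Si](CC)(CC)CC)C(C)=C)c(O[Si](C(C)C)(C(C)C)C(C)C)cc(OC)c1C(=O)[C@H](O[Si](CC)(CC)CC)Cc1ccc(OCOC)cc1OCOC | intermediate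
15 | 7‑O‑TIPS α‑hydroxy dihydrochalcone (name in step 11) | C=C(C)[C@H](CCC(C)(C)O)Cc1c(O[Si](C(C)C)(C(C)C)C(C)C)cc(OC)c(C(=O)[C@H](O)Cc2ccc(O)cc2O)c1O | intermediate
16 | 7‑O‑TIPS flavanonol (name in step 12) | C=C(C)[C@H](CCC(C)(C)O)Cc1c(O[Si](C(C)C)(C(C)C)C(C)C)cc(OC)c2c1O[C@H](c1ccc(O)cc1O)[C@@H](O)C2=O | intermediate
17 | (2R,3R)‑2‑(2,4‑dihydroxyphenyl)‑3,7‑dihydroxy‑8‑[(2R)‑5‑hydroxy‑5‑methyl‑2‑(prop‑1‑en‑2‑yl)hexyl]‑5‑methoxy‑2,3‑dihydro‑4H‑chromen‑4‑one | C=C(C)[C@H](CCC(C)(C)O)Cc1c(O)cc(OC)c2c1O[C@H](c1ccc(O)cc1O)[C@@H](O)C2=O | target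

## Summary

Total steps: 13.
Longest linear sequence: 10 (steps 1–6, then 10–13, from limonene oxide).

Steps most likely to fail:

1. **Step 5, benzannulation.** The alkoxy‑substituted vinylketene may oligomerise or the electrocyclic cascade may stall at the vinylcyclobutenone. Fallback: abandon ring construction; saponify 4, convert the acid to the nor‑bromide by Barton decarboxylative bromination, and alkylate 2‑lithio‑5‑methoxy‑1,3‑bis(methoxymethoxy)benzene, so the C8–C1'' bond is made by SN2 on a bought ring.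
2. **Step 12, DDQ cyclisation.** Risks are over‑oxidation to the flavonol and tautomerisation of the quinone methide to a chalcone, which would destroy C3. Fallback: carry C2 at the alcohol level instead; add the B‑ring aryl Grignard to an α‑silyloxy aldehyde derived from (R)‑glyceraldehyde acetonide, then close the ring by acid‑catalysed SN1 etherification with no oxidant.
3. **Step 10, aryllithium addition to the enolisable α‑silyloxy ester.** Risks are deprotonation at C3 (erosion of ee) and lithiation at the wrong site. Fallback: O‑acylate phenol 7 with the acid chloride corresponding to 13 and use a Lewis‑acid Fries rearrangement to form the C4–C4a bond, removing the organolithium step.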